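**Retrosynthetic overview**

1. The C4–C1′ bond, the C5=C6 double bond and the C11 hydroxyl are made last, by joining 2,4-diformylphloroglucinol, isovaleraldehyde and water with an aromadendr-4-ene. Its C6–C7–C11 cyclopropane, a ring absent from the target, is opened in that step.
2. The five-membered ring (C1–C2–C3–C4–C5) of this hydroazulene is not built in its final size. It arises by contraction of six-membered ring A (C1, C2, C3, C4, C5, C10) of a eudesmane-type decalin; the same 1,2-shift of C5 from C10 to C1 expands ring B to the seven-membered ring.
3. Enabling feature: the cross-conjugated dienone C1=C2–C3(=O)–C4(CH3)=C5 in ring A next to the quaternary, methyl-bearing C10. Light bonds C1 to C5, the C4 methyl group steers cleavage of C5–C10, and water takes the charge at C10. The C3 carbonyl and the C10 hydroxyl are removed afterwards.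
4. Ring order: ring B from (+)-dihydrocarvone; ring A by Robinson annulation; cyclopropane by γ-alkylation; five- and seven-membered rings together in the photochemical step; arene unit last.

Key step: step 5

Remark: carbons are numbered as in eudesmane (decalins) and guaiane/aromadendrane (hydroazulenes), C1′ is the benzylic carbon, and β is the face of the C7 side chain; commercial (+)-dihydrocarvone contains its C2 epimer, which gives the same enolate.

**Route**

Step 1
Reactants: 1 (+)-dihydrocarvone; 2 ethyl vinyl ketone
Product: 5 (−)-10-epi-α-cyperone, via 1,5-diketone 3 (not isolated), via ketol 4 (not isolated)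
Conditions: KOH (cat.), EtOH, −10 °C to rt, then reflux
Reagents that add atoms: none
Why: Robinson annulation (Michael addition, then aldol condensation): the more substituted enolate of 1 should be attacked axially in the chair-like transition state that keeps the isopropenyl group equatorial, so the new chain enters cis to the isopropenyl group and C10 is set with its methyl group trans to the C7 side chain (10α-methyl, 7β-isopropenyl), the C2 centre of 1 being erased in the enolate.

Step 2
Reactants: 5 (−)-10-epi-α-cyperone
Product: 6 11-bromo-10-epi-eudesm-4-en-3-one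
Conditions: HBr (33% in AcOH), 0 °C
Reagents that add atoms: hydrogen bromide, Br
Why: Markovnikov hydrobromination of the electron-rich 1,1-disubstituted alkene should give the tertiary bromide while the electron-poor enone double bond stays; no stereocentre is formed.

Step 3
Reactants: 6 11-bromo-10-epi-eudesm-4-en-3-one
Product: 7 10-epi-maali-4-en-3-one (6αH,7αH; cyclopropane C6–C7–C11 on the β face)
Conditions: KOH, MeOH, 0 °C to rt
Reagents that add atoms: none
Why: Base removes the only γ-hydrogen (C6) and the dienolate closes the three-membered ring on the tertiary bromide (3-exo-tet γ-alkylation, the carone-type cyclisation); the C6–C11 bond can only form on the β face where C7 holds C11, which sets C6 (H α) and blocks C6 against later enolisation.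

Step 4
Reactants: 7 10-epi-maali-4-en-3-one
Product: 8 10-epi-maali-1,4-dien-3-one
Conditions: DDQ, dioxane, reflux
Reagents that add atoms: none
Why: DDQ dehydrogenation of a Δ4-3-ketone through its dienol should introduce the C1=C2 double bond (C6 is blocked by the cyclopropane) and give the cross-conjugated dienone without touching a stereocentre.

Step 5
Reactants: 8 10-epi-maali-1,4-dien-3-one
Product: 10 10β-hydroxy-1βH-aromadendr-4-en-3-one, via 1,5-bonded zwitterion 9 (not isolated)
Conditions: hν (254 nm, quartz), AcOH–H2O 1:1, N2, rt
Reagents that add atoms: water, O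
Why: Excitation of the cross-conjugated dienone bonds C1 to C5 (formally a 3-exo closure inside ring A) and gives the bicyclo[3.1.0]hexenone zwitterion 9, whose cyclopropane C1–C5–C10 is not part of the target. In aqueous acetic acid 9 is protonated on oxygen and the C4 methyl group localises the positive charge at C4, so the cyclopropane opens at C5–C10 (not C1–C10) while water attacks C10 from the side opposite to the departing C5. The net result is a 1,2-shift of C5 from C10 to C1: ring A (six atoms) contracts to the cyclopentenone C1–C2–C3–C4–C5 and ring B expands to the seven-membered ring by insertion of C1 between C5 and C10. The closest known reaction is the photorearrangement of 4-methyl cross-conjugated cyclohexadienones of the santonin and dehydrocyperone type to 10-hydroxy-hydroazulenones. C1 (H β) is fixed by the 10α-methyl configuration of 8, because the C1–C5 bond can only form on the face of C5 that gives a cis-fused cyclopropane, and C10 (OH β, CH3 α) follows from inversion at C10. The step needs 5/7 formation in preference to the spiro and lumiketone pathways, which the C4 methyl group and the protic acidic medium should secure, and it must leave the C6–C7–C11 cyclopropane intact.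

Step 6
Reactants: 10 10β-hydroxy-1βH-aromadendr-4-en-3-one
Product: 11 3,3-ethylenedithio-1βH-aromadendr-4-en-10β-ol
Conditions: HS(CH2)2SH, Zn(OTf)2 (cat.), CH2Cl2, rt
Reagents that add atoms: ethane-1,2-dithiol, SCCS
Why: Lewis-acid-catalysed dithioketalisation is selective for the ketone carbonyl and should be mild enough to spare the tertiary alcohol and the vinylcyclopropane; no stereocentre changes.

Step 7
Reactants: 11 3,3-ethylenedithio-1βH-aromadendr-4-en-10β-ol
Product: 12 1βH-aromadendr-4-en-10β-ol
Conditions: Raney Ni (acetone-deactivated), EtOH, reflux
Reagents that add atoms: none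
Why: Mozingo reduction: hydrogenolysis of both C–S bonds turns C3 into CH2, and the hindered tetrasubstituted C4=C5 bond should be neither hydrogenated nor moved on deactivated nickel.

Step 8
Reactants: 12 1βH-aromadendr-4-en-10β-ol
Product: 13 methyl oxalate of 12
Conditions: ClC(O)CO2Me, Et3N, DMAP (cat.), CH2Cl2, 0 °C to rt
Reagents that add atoms: methyl oxalyl chloride, COC(=O)C(=O)Cl
Why: Acylation of the hindered tertiary alcohol with the small, very electrophilic acid chloride under DMAP catalysis prepares the C10–O bond for homolysis; the configuration is untouched.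

Step 9
Reactants: 13 methyl oxalate of 12
Product: 14 aromadendr-4-ene (1βH,10βH; isoledene skeleton)
Conditions: Bu3SnH (excess, 0.5 M), AIBN (cat.), PhMe, 110 °C
Reagents that add atoms: none
Why: Radical deoxygenation of a tertiary methyl oxalate (Barton–McCombie type): the stannyl radical adds to the oxalate carbonyl, the C10–O bond breaks, and the planar C10 radical should take hydrogen from Bu3SnH on the exo face of the cycloheptane ring, cis to H1 and away from the transannular C5–C6 unit, which sets C10 (H β, CH3 α); the high stannane concentration should trap the radical before it can add to C5.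

Step 10
Reactants: 14 aromadendr-4-ene (1βH,10βH); 15 2,4-diformylphloroglucinol; 16 isovaleraldehyde
Product: 18 (−)-macrocarpal D, via o-quinone methide 17 (not isolated)
Conditions: NaOAc, AcOH–H2O 4:1, 70 °C
Reagents that add atoms: water, O
Why: Proposed new method: Knoevenagel condensation of 15 and 16 gives o-quinone methide 17, whose benzylic carbon should be attacked by C4 of the tetrasubstituted C4=C5 alkene; the resulting C5 cation is a cyclopropylcarbinyl cation that opens at C6–C11 to the C5=C6 alkene and a tertiary C11 cation, which water captures; the closest known reactions are the three-component o-quinone-methide/terpene couplings that give euglobal-type chromans and the electrophilic (Prins-type) ring opening of vinylcyclopropanes; C4 should be set by attack on the β face, opposite to C10 and its methyl group, and C1′ by a chroman-like approach with the isobutyl group turned away from C3, the C1′ epimer being the expected separable by-product.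

**Compound list**

1 | (+)-dihydrocarvone, (2R,5R)-2-methyl-5-(prop-1-en-2-yl)cyclohexan-1-one | C[C@@H]1CC[C@H](CC1=O)C(C)=C | starting material
2 | ethyl vinyl ketone (pent-1-en-3-one) | CCC(=O)C=C | starting material
3 | 1,5-diketone: 2-methyl-2-(3-oxopentyl)-5-isopropenylcyclohexanone, new chain cis to the isopropenyl group | CCC(=O)CC[C@@]1(C)CC[C@@H](C(C)=C)CC1=O | intermediate
4 | ketol: 5-hydroxy-10-epi-eudesm-11-en-3-one (C4 and C5 not defined, removed in the same operation) | CC1C(=O)CC[C@@]2(C)CC[C@@H](C(C)=C)CC12O | intermediate
5 | (−)-10-epi-α-cyperone, (4aR,7R)-1,4a-dimethyl-7-(prop-1-en-2-yl)-4,4a,5,6,7,8-hexahydronaphthalen-2(3H)-one | CC1=C2C[C@H](C(C)=C)CC[C@]2(C)CCC1=O | intermediate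
6 | 11-bromo-10-epi-eudesm-4-en-3-one, (4aR,7R)-7-(2-bromopropan-2-yl)-1,4a-dimethyl-4,4a,5,6,7,8-hexahydronaphthalen-2(3H)-one | CC1=C2C[C@H](C(C)(C)Br)CC[C@]2(C)CCC1=O | intermediate
7 | 10-epi-maali-4-en-3-one (eudesm-4-en-3-one with a C6–C11 bond; 6αH, 7αH, 10α-methyl) | CC1=C2[C@H]3[C@H](C3(C)C)CC[C@]2(C)CCC1=O | intermediate
8 | 10-epi-maali-1,4-dien-3-one | CC1=C2[C@H]3[C@H](C3(C)C)CC[C@]2(C)C=CC1=O | intermediate
9 | 1,5-bonded zwitterion (oxyallyl cation on C2–C3–C4, cyclopropane C1–C5–C10) | C[C+]1C([O-])=C[C@@H]2[C@@]3(C)CC[C@H]4C(C)(C)[C@H]4[C@@]123 | intermediate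
10 | 10β-hydroxy-1βH-aromadendr-4-en-3-one (10α-methyl, 6αH, 7αH) | CC1=C2[C@H]3[C@H](C3(C)C)CC[C@](C)(O)[C@H]2CC1=O | intermediate
11 | 3,3-ethylenedithio-1βH-aromadendr-4-en-10β-ol | CC1=C2[C@H]3[C@H](C3(C)C)CC[C@](C)(O)[C@H]2CC14SCCS4 | intermediate
12 | 1βH-aromadendr-4-en-10β-ol (10α-methyl) | CC1=C2[C@H]3[C@H](C3(C)C)CC[C@](C)(O)[C@H]2CC1 | intermediate
13 | methyl oxalate of 12 | CC1=C2[C@H]3[C@H](C3(C)C)CC[C@](C)(OC(=O)C(=O)OC)[C@H]2CC1 | intermediate
14 | aromadendr-4-ene (1βH,10βH), (1aR,4R,4aR,7bS)-1,1,4,7-tetramethyl-1a,2,3,4,4a,5,6,7b-octahydro-1H-cyclopropa[e]azulene | CC1=C2[C@H]3[C@H](C3(C)C)CC[C@@H](C)[C@H]2CC1 | intermediate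
15 | 2,4-diformylphloroglucinol (2,4,6-trihydroxybenzene-1,3-dicarbaldehyde) | O=Cc1c(O)cc(O)c(C=O)c1O | starting material
16 | isovaleraldehyde (3-methylbutanal) | CC(C)CC=O | starting material
17 | o-quinone methide from 15 and 16 | CC(C)CC=C1C(=O)C(C=O)=C(O)C(C=O)=C1O | intermediate
18 | (−)-macrocarpal D | CC(C)C[C@@H](c1c(O)c(C=O)c(O)c(C=O)c1O)[C@@]1(C)CC[C@H]2C1=C[C@H](C(C)(C)O)CC[C@H]2C | target

**Step count and risks**

Total steps: 10. Longest linear sequence: 10 steps (from 1).

Steps most likely to fail:

1. Step 10 (Proposed new method). The phenol oxygen may close onto the C5 cation (hetero-Diels–Alder outcome) faster than the cyclopropane opens, acetate may compete with water at C11, and facial control at C4 and C1′ may be low. Fallback with known chemistry, setting out from 14: heating 14 with 15 and 16 under the usual water-free conditions for such couplings (NaOAc, AcOH, 80 °C) should take 17 through the hetero-Diels–Alder addition across C4=C5 and give the cis-fused chroman F1. Treating this with TsOH (cat.) in THF–H2O at rt should ionise the tertiary cyclopropylcarbinyl aryl ether, open the cyclopropane to the homoallyl cation and hydrate C11, which comes back to the route at 18.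

2. Step 7. The cyclopropane conjugated to the double bond may undergo hydrogenolysis on the nickel surface, and C4=C5 may migrate or be saturated. Fallback, setting out from 10: Luche reduction (NaBH4, CeCl3·7H2O, MeOH, 0 °C) should give the allylic diol F2. Ac2O, pyridine and DMAP should acylate only its secondary hydroxyl to the allylic acetate F3. Pd(PPh3)4 with LiBHEt3 in THF should then deliver hydride to the less hindered C3 end of the π-allyl complex (Tsuji–Trost-type reduction), which comes back to the route at 12 and makes step 6 unnecessary.

3. Step 9. The homoallylic C10 radical may re-close onto C5 (3-exo) and reopen toward the less strained decalin skeleton, reversing the ring contraction, and facial control of hydrogen-atom transfer may be lost. Fallback without radicals, setting out from 12: SOCl2 and pyridine at −20 °C should eliminate anti (H1 is cis to the hydroxyl and cannot be lost) to the exocyclic alkene F4. H2 with RhCl(PPh3)3 in benzene should reduce only this 1,1-disubstituted double bond from the exo face, which comes back to the route at 14.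

**Further compounds**

F1 | step 10 | chroman from hetero-Diels–Alder addition of 17 across C4=C5 of 14 (aryl oxygen on C5 and C1′ on C4, both β) | CC(C)C[C@H]1c2c(O)c(C=O)c(O)c(C=O)c2O[C@]23[C@H]4[C@H](C4(C)C)CC[C@@H](C)[C@H]2CC[C@]13C
F2 | step 7 | 1βH-aromadendr-4-ene-3,10β-diol (C3 epimers) | CC1=C2[C@H]3[C@H](C3(C)C)CC[C@](C)(O)[C@H]2CC1O
F3 | step 7 | 3-acetoxy-1βH-aromadendr-4-en-10β-ol (C3 epimers) | CC1=C2[C@H]3[C@H](C3(C)C)CC[C@](C)(O)[C@H]2CC1OC(C)=O
F4 | step 9 | 1βH-aromadendra-4,10(14)-diene | CC1=C2[C@H]3[C@H](C3(C)C)CCC(=C)[C@H]2CC1
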